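**Strategy.** The flavanone is disconnected across ring C at the O1–C2 and C3–C4 bonds. O1, C8a, C4a and C4 then belong to a fully substituted salicylaldehyde and the C2–C3 unit to 3,4-dimethoxystyrene. Because ring B carries two methoxy groups, this alkene is a potent π-nucleophile and its aryl-bearing carbon ends up as C2. A chiral Brønsted acid and trimethyl orthoformate convert the aldehyde into a 4-methoxy ortho-quinone methide, which takes up the styrene in one enantioselective oxa-[4+2] step. This closes ring C, sets C2 and leaves C4 as a methyl ether one oxidation level below the ketone. The precursor is 2-hydroxy-3,5-diprenyl-4-(triisopropylsilyloxy)benzaldehyde, with only the 2-hydroxyl free.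

Key step: step 4

Remarks on the chemistry:
- Compounds 9–13 use flavan numbering (O1, C2, C3, C4, C4a, C5–C8, C8a; ring B primed).
- Assumption: the (R)-configured catalyst is taken to give the (2S,4S) adduct; if the sense of induction is the opposite, the (S)-catalyst is used and nothing else changes.
- Precursor design: the oxygen that becomes O7 carries a triisopropylsilyl group and not a smaller silyl group. It is para to C4, which turns cationic in steps 4 and 5, and that makes a small silyl group liable to transfer to methanol or water. The bulky group between two prenyl groups should stay.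

**Route**

Step 1
Reactants: 1 2,4-dihydroxybenzaldehyde
Product: 2 2,4-dihydroxy-3,5-diiodobenzaldehyde
Conditions: NIS (2.2 equiv), TFA (10 mol %), MeCN, 0 °C to rt
Reagents that add atoms: N-iodosuccinimide, O=C1CCC(=O)N1I
Why: Electrophilic aromatic iodination; C3 and C5 are each ortho or para to both hydroxyl groups while C6 is meta to both, so two equivalents of the iodinating agent should stop at the 3,5-diiodide.

Step 2
Reactants: 2 2,4-dihydroxy-3,5-diiodobenzaldehyde; 3 tributyl(3-methylbut-2-enyl)stannane
Product: 4 2,4-dihydroxy-3,5-bis(3-methylbut-2-en-1-yl)benzaldehyde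
Conditions: 3 (3 equiv), Pd(PPh3)4 (10 mol %), degassed DMF, 90 °C
Reagents that add atoms: none
Why: Twofold Stille coupling of aryl iodides with an allylic stannane, which tolerates free phenols and leaves the aldehyde alone in the absence of a Lewis acid; the allyl–palladium intermediate should reductively eliminate at its unsubstituted terminus and so give linear prenyl groups.

Step 3
Reactants: 4 2,4-dihydroxy-3,5-bis(3-methylbut-2-en-1-yl)benzaldehyde
Product: 5 2-hydroxy-3,5-bis(3-methylbut-2-en-1-yl)-4-[(triisopropylsilyl)oxy]benzaldehyde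
Conditions: TIPSCl (1.1 equiv), imidazole (2.5 equiv), DMF, 0 °C to rt
Reagents that add atoms: triisopropylsilyl chloride, CC(C)[Si](Cl)(C(C)C)C(C)C
Why: Selective silylation of a phenol; the 2-hydroxyl is locked in a hydrogen bond to the formyl oxygen, whereas the 4-hydroxyl is the more acidic (para to the formyl group) and is not chelated, so it should react first.

Step 4
Reactants: 5 2-hydroxy-3,5-bis(3-methylbut-2-en-1-yl)-4-[(triisopropylsilyl)oxy]benzaldehyde; 6 trimethyl orthoformate; 7 3,4-dimethoxystyrene
Product: 10 (2S,4S)-cis-2-(3,4-dimethoxyphenyl)-4-methoxy-6,8-bis(3-methylbut-2-en-1-yl)-7-[(triisopropylsilyl)oxy]chromane, via dimethyl acetal 8 (not isolated), via methoxy ortho-quinone methide 9 (not isolated)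
Conditions: 6 (2 equiv), (R)-3,3'-bis(2,4,6-triisopropylphenyl)-1,1'-binaphthalene-2,2'-diyl N-(trifluoromethylsulfonyl)phosphoramide (10 mol %), 5 Å MS, toluene, rt, 1 h; then −30 °C, 7 (2.5 equiv) added over 2 h; Et3N quench
Reagents that add atoms: none
Why: Proposed new method: the acid first catalyses acetal exchange between 5 and 6 to give 8, which loses methanol to an oxocarbenium ion that is also the O-protonated form of the (E)-4-methoxy ortho-quinone methide 9 and stays hydrogen-bonded and ion-paired to the chiral phosphoramide anion; the CH2 terminus of 7 attacks C4 and O1 then closes on the developing 3,4-dimethoxybenzylic cation at C2, an asynchronous inverse-demand oxa-[4+2] cycloaddition pulled forward by rearomatisation of ring A. The closest known reactions are the racemic acid-catalysed three-component coupling of salicylaldehydes, orthoformates and styrenes to 4-alkoxy-2-arylchromans and the chiral N-triflylphosphoramide-catalysed cycloaddition of 4-aryl ortho-quinone methides with styrenes, so only their combination is untested. Ring C is closed by an intermolecular [4+2] annulation in which the C3–C4 bond forms first and the six-membered ring is completed by O1–C2 bond formation. C4 is set by the face of 9 that the 3,3'-aryl groups of the bound anion leave open, and C2 is set relative to C4 by the endo approach of the aryl group of 7 to the E-configured heterodiene, which gives the 2,4-cis adduct; a trans isomer formed on the same face would carry the opposite C2 configuration and is therefore removed by chromatography before C4 is erased. The step needs regioselectivity (aryl at C2), chemoselectivity for 7 over the prenyl alkenes and survival of the acid-labile groups: the polarisation of both partners fixes the regiochemistry, 7 is by far the strongest π-nucleophile present and is used in excess, neither prenyl group is ortho to the formyl carbon so none can reach C4, and the 2-hydroxyl is the only free phenol. A catalytic acid at low temperature, with sieves to take up methanol, is expected to spare the C8 prenyl group next to O1–H, the hindered silyl ether and the new O1–C2 bond.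

Step 5
Reactants: 10 (2S,4S)-cis-2-(3,4-dimethoxyphenyl)-4-methoxy-6,8-bis(3-methylbut-2-en-1-yl)-7-[(triisopropylsilyl)oxy]chromane
Product: 11 (2S,4RS)-2-(3,4-dimethoxyphenyl)-6,8-bis(3-methylbut-2-en-1-yl)-7-[(triisopropylsilyl)oxy]chroman-4-ol (mixture of C4 epimers)
Conditions: CSA (10 mol %), THF/H2O (4:1), 0 °C to rt; NaHCO3 quench
Reagents that add atoms: water, O
Why: SN1 solvolysis of a benzylic methyl ether; the C4 cation is stabilised by O1 (ortho) and the 7-silyloxy group (para), so methanol should be exchanged for water under acid too mild to ionise the O1–C2 bond or protonate the prenyl alkenes, and the loss of configuration at C4 is harmless because C4 becomes the carbonyl carbon.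

Step 6
Reactants: 11 (2S,4RS)-2-(3,4-dimethoxyphenyl)-6,8-bis(3-methylbut-2-en-1-yl)-7-[(triisopropylsilyl)oxy]chroman-4-ol
Product: 12 (2S)-2-(3,4-dimethoxyphenyl)-6,8-bis(3-methylbut-2-en-1-yl)-7-[(triisopropylsilyl)oxy]chroman-4-one
Conditions: activated MnO2 (15 equiv), CH2Cl2, rt
Reagents that add atoms: none
Why: MnO2 oxidation of an electron-rich benzylic secondary alcohol, in which both C4 epimers converge on one ketone; the neutral heterogeneous conditions leave the prenyl alkenes and the silyl ether alone, and no base is present that could open ring C through the C3 enolate and scramble C2.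

Step 7
Reactants: 12 (2S)-2-(3,4-dimethoxyphenyl)-6,8-bis(3-methylbut-2-en-1-yl)-7-[(triisopropylsilyl)oxy]chroman-4-one
Product: 13 (2S)-2-(3,4-dimethoxyphenyl)-7-hydroxy-6,8-bis(3-methylbut-2-en-1-yl)chroman-4-one (IN0946)
Conditions: TBAF (1.2 equiv), AcOH (1.2 equiv), THF, 0 °C; pH 7 buffer work-up
Reagents that add atoms: none
Why: Fluoride cleavage of an aryl silyl ether whose phenoxide is a good leaving group (para to the ketone); buffering with acetic acid keeps the medium from deprotonating C3, which would open ring C to the chalcone by E1cB and racemise C2.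

**Compound list**

1 | 2,4-dihydroxybenzaldehyde | O=Cc1ccc(O)cc1O | starting material
2 | 2,4-dihydroxy-3,5-diiodobenzaldehyde | O=Cc1cc(I)c(O)c(I)c1O | intermediate
3 | tributyl(3-methylbut-2-enyl)stannane | CCCC[Sn](CCCC)(CCCC)CC=C(C)C | starting material
4 | 2,4-dihydroxy-3,5-bis(3-methylbut-2-en-1-yl)benzaldehyde | O=Cc1cc(CC=C(C)C)c(O)c(CC=C(C)C)c1O | intermediate
5 | 2-hydroxy-3,5-bis(3-methylbut-2-en-1-yl)-4-[(triisopropylsilyl)oxy]benzaldehyde | O=Cc1cc(CC=C(C)C)c(O[Si](C(C)C)(C(C)C)C(C)C)c(CC=C(C)C)c1O | intermediate
6 | trimethyl orthoformate | COC(OC)OC | starting material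
7 | 3,4-dimethoxystyrene | C=Cc1ccc(OC)c(OC)c1 | starting material
8 | 6-(dimethoxymethyl)-2,4-bis(3-methylbut-2-en-1-yl)-3-[(triisopropylsilyl)oxy]phenol (dimethyl acetal of 5; not isolated) | COC(OC)c1cc(CC=C(C)C)c(O[Si](C(C)C)(C(C)C)C(C)C)c(CC=C(C)C)c1O | intermediate
9 | (E)-6-(methoxymethylidene)-2,4-bis(3-methylbut-2-en-1-yl)-3-[(triisopropylsilyl)oxy]cyclohexa-2,4-dien-1-one (4-methoxy ortho-quinone methide, present as its ion pair with the acid; not isolated) | CO/C=C1\C=C(CC=C(C)C)C(O[Si](C(C)C)(C(C)C)C(C)C)=C(CC=C(C)C)C1=O | intermediate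
10 | (2S,4S)-cis-2-(3,4-dimethoxyphenyl)-4-methoxy-6,8-bis(3-methylbut-2-en-1-yl)-7-[(triisopropylsilyl)oxy]chromane | COc1ccc([C@@H]2C[C@H](OC)c3cc(CC=C(C)C)c(O[Si](C(C)C)(C(C)C)C(C)C)c(CC=C(C)C)c3O2)cc1OC | intermediate
11 | (2S,4RS)-2-(3,4-dimethoxyphenyl)-6,8-bis(3-methylbut-2-en-1-yl)-7-[(triisopropylsilyl)oxy]chroman-4-ol (C4 epimer mixture) | COc1ccc([C@@H]2CC(O)c3cc(CC=C(C)C)c(O[Si](C(C)C)(C(C)C)C(C)C)c(CC=C(C)C)c3O2)cc1OC | intermediate
12 | (2S)-2-(3,4-dimethoxyphenyl)-6,8-bis(3-methylbut-2-en-1-yl)-7-[(triisopropylsilyl)oxy]chroman-4-one | COc1ccc([C@@H]2CC(=O)c3cc(CC=C(C)C)c(O[Si](C(C)C)(C(C)C)C(C)C)c(CC=C(C)C)c3O2)cc1OC | intermediate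
13 | (2S)-2-(3,4-dimethoxyphenyl)-7-hydroxy-6,8-bis(3-methylbut-2-en-1-yl)chroman-4-one (IN0946) | COc1ccc([C@@H]2CC(=O)c3cc(CC=C(C)C)c(O)c(CC=C(C)C)c3O2)cc1OC | target

**Step count**

Total steps: 7. Longest linear sequence: 7 steps (1 to 13).

**Steps most likely to fail**

1. Step 4. The chiral anion may bind the cationic intermediate too loosely, so that face selectivity or the cis/trans ratio is poor. The acid may also polymerise the electron-rich styrene, or add the O1–H group across the neighbouring C8 prenyl alkene. The fallback uses known chemistry and moves stereocontrol to a resolution.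
   - It sets out from 5. The same three components are joined with Sc(OTf)3 (10 mol %) in CH2Cl2 at room temperature, the known racemic version, which should give racemic 2-(3,4-dimethoxyphenyl)-4-methoxy-6,8-diprenyl-7-(triisopropylsilyloxy)chromane F1 as a cis/trans mixture.
   - Hydrolysis as in step 5 should give the racemic chroman-4-ol F2, and MnO2 oxidation as in step 6 the racemic silyl-protected flavanone F3.
   - F3 is then resolved kinetically by asymmetric transfer hydrogenation with RuCl(p-cymene)[(R,R)-TsDPEN] and HCO2H/Et3N in EtOAc, stopped near half conversion; this is an established way to resolve flavanones.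
   - The catalyst is expected to reduce the 2R ketone to the (2R,4R)-cis-chroman-4-ol F4 and to leave the 2S ketone. After chromatography this ketone is compound 12, where the route resumes.

2. Step 2. The acidic phenols may protonate the stannane, the second coupling may stall at the hindered mono-prenylated iodide, or the allyl unit may transpose to the 1,1-dimethylallyl isomer.
   - The fallback sets out from 2. Stille coupling with allyltributylstannane (Pd(PPh3)4, DMF, 80 °C) transfers a smaller group with no regiochemical ambiguity and should give 3,5-diallyl-2,4-dihydroxybenzaldehyde F5.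
   - Cross-metathesis of F5 with 2-methyl-2-butene (co-solvent) and the second-generation Grubbs catalyst (H2IMes)(PCy3)Cl2Ru=CHPh in CH2Cl2 at 40 °C should then turn both allyl groups into prenyl groups and return to 4.

3. Step 5. The C4 cation may lose a proton from C3 and eliminate to the flav-3-ene instead of taking up water. The acid may also cause silyl loss, prenyl cyclisation or partial ionisation at C2.
   - The fallback sets out from 10 and avoids acid solvolysis. TBAF/AcOH in THF at 0 °C first frees the phenol to give (2S,4S)-2-(3,4-dimethoxyphenyl)-7-hydroxy-4-methoxy-6,8-diprenylchromane F6.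
   - In acetate-buffered aqueous MeCN (pH about 5, 40 °C) the free para-hydroxyl should push out methanol to give the para-quinone methide F7 (not isolated). Water adds to it at C4 to give (2S,4RS)-2-(3,4-dimethoxyphenyl)-7-hydroxy-6,8-diprenylchroman-4-ol F8. This is the known solvolysis mode of para-hydroxybenzyl ethers.
   - MnO2 in EtOAc at room temperature should then oxidise the benzylic carbinol of F8 selectively to 13, so the path rejoins the route at the target.

**Further compounds**

F1 | step 4 | racemic 2-(3,4-dimethoxyphenyl)-4-methoxy-6,8-bis(3-methylbut-2-en-1-yl)-7-[(triisopropylsilyl)oxy]chromane (cis/trans mixture) | COc1ccc(C2CC(OC)c3cc(CC=C(C)C)c(O[Si](C(C)C)(C(C)C)C(C)C)c(CC=C(C)C)c3O2)cc1OC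
F2 | step 4 | racemic 2-(3,4-dimethoxyphenyl)-6,8-bis(3-methylbut-2-en-1-yl)-7-[(triisopropylsilyl)oxy]chroman-4-ol (diastereomer mixture) | COc1ccc(C2CC(O)c3cc(CC=C(C)C)c(O[Si](C(C)C)(C(C)C)C(C)C)c(CC=C(C)C)c3O2)cc1OC
F3 | step 4 | racemic 2-(3,4-dimethoxyphenyl)-6,8-bis(3-methylbut-2-en-1-yl)-7-[(triisopropylsilyl)oxy]chroman-4-one | COc1ccc(C2CC(=O)c3cc(CC=C(C)C)c(O[Si](C(C)C)(C(C)C)C(C)C)c(CC=C(C)C)c3O2)cc1OC
F4 | step 4 | (2R,4R)-cis-2-(3,4-dimethoxyphenyl)-6,8-bis(3-methylbut-2-en-1-yl)-7-[(triisopropylsilyl)oxy]chroman-4-ol | COc1ccc([C@H]2C[C@@H](O)c3cc(CC=C(C)C)c(O[Si](C(C)C)(C(C)C)C(C)C)c(CC=C(C)C)c3O2)cc1OC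
F5 | step 2 | 2,4-dihydroxy-3,5-di(prop-2-en-1-yl)benzaldehyde | O=Cc1cc(CC=C)c(O)c(CC=C)c1O
F6 | step 5 | (2S,4S)-2-(3,4-dimethoxyphenyl)-4-methoxy-6,8-bis(3-methylbut-2-en-1-yl)chroman-7-ol | COc1ccc([C@@H]2C[C@H](OC)c3cc(CC=C(C)C)c(O)c(CC=C(C)C)c3O2)cc1OC
F7 | step 5 | (2S)-2-(3,4-dimethoxyphenyl)-6,8-bis(3-methylbut-2-en-1-yl)-2,3-dihydro-7H-chromen-7-one (para-quinone methide, not isolated) | COc1ccc([C@@H]2CC=C3C=C(CC=C(C)C)C(=O)C(CC=C(C)C)=C3O2)cc1OC
F8 | step 5 | (2S,4RS)-2-(3,4-dimethoxyphenyl)-6,8-bis(3-methylbut-2-en-1-yl)chromane-4,7-diol (C4 epimer mixture) | COc1ccc([C@@H]2CC(O)c3cc(CC=C(C)C)c(O)c(CC=C(C)C)c3O2)cc1OC
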